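## Structural features

The target 17 is a flavonol. A benzene ring A (C4a, C5, C6, C7, C8, C8a) is fused along the C4a–C8a bond to a 4-pyranone ring C (O1, C2, C3, C4). A 4-methoxyphenyl ring B is joined to C2 by a single bond, and C3 carries a free hydroxyl. Ring A holds methoxyls on all four remaining carbons (C5 to C8), so it is a hexasubstituted benzene with no C–H left. The target is flat and has no stereocentre; the only stereocentres in the plan are the adjacent C2 and C3 of flavanone 15, which are made together and erased together. Fragile points are the 5-methoxyl (peri to the C4 carbonyl, easily lost to Lewis or strong protic acids through chelation), the 3-hydroxy-enone (metal-chelating, oxidised in basic air) and the electron-rich phenols on the way to ring A, which oxidise to quinones. The real difficulty is ring A: an acyl carbon and an aryl ether oxygen must sit on neighbouring carbons of a ring that already bears four contiguous methoxyls, and the one hydroxyl on C3 must stay distinct from five methyl ethers. The key step uses the fact that C4a and C8a are neighbours and that the C5/C8 and C6/C7 methoxyls mirror each other across the midpoint of the C4a–C8a bond. Ring A can therefore enter as the symmetric 3,4,5,6-tetramethoxybenzyne 13, which accepts O1 and C4 from one carboxylic acid with no regiochemical question.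

## Logic of the disconnections

**17 to 16.** The O3–CH2 bond of a benzyl group is cut. O3 has to travel through the route as an ether that differs from the five methyl ethers, and a benzyl group leaves by hydrogenolysis, which methyl ethers ignore. The skeleton is unchanged, but the hydroxyl problem is settled. The forward step must cleave one benzylic C–O bond without saturating C2=C3 or touching the C4 carbonyl.

**16 to 15.** Two hydrogens are put back on C2 and C3. A saturated C2–C3 bond is what conjugate addition of O1 to C2 leaves behind, so 15 is the direct product of a ring closure. The forward dehydrogenation must work on any cis/trans mixture of 15, must also take along any 14 that has not closed, and must spare the benzyl ether and the 5-methoxyl.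

**15 to 8 and 12.** First O1–C2 is cut (retro-oxa-Michael) to reach 14. Then C4–C4a and O1–C8a are cut together, which leaves 13 and 12; 13 is released from 8. These two bonds sit on adjacent carbons of a ring that is symmetric about that edge, so one symmetric aryne can take up both atoms of a single carboxyl group. The gain is large: a bicyclic hexasubstituted aryl ketone falls into one symmetric C6 unit and an open-chain acid that already holds O1, C2, C3, C4, O3 and ring B. The forward step must move the acyl group to carbon before the aryl anion is protonated, and the phenoxide must then add 6-endo to an enone that carries donor groups.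

**8 to 5.** The C–Si bond and the O–S bond of the triflate are cut, through 7 and 6. Silicon is delivered from oxygen to the neighbouring carbon, so the bromine of 5 marks where the silyl group will sit. This reduces the aryne precursor to an ortho-bromophenol. The forward step needs bromine–lithium exchange to be faster than attack at silicon, and the crowded phenoxide 7 must still take a triflyl group.

**5 to 4.** The C–Br bond is cut. Only one ring position of 4 is open, so no regiochemistry arises. The forward bromination must substitute the ring without oxidising the electron-rich phenol to a quinone.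

**4 to 1.** The aryl C–O(H) bond is cut, through 3 (C–B) and 2 (C–Li). The two ring hydrogens of 1 are equivalent and each lies ortho to a methoxyl, so metalation gives one product. This brings ring A back to a purchasable arene. The forward step needs clean monolithiation and an oxidation that stops at the phenol.

**12 to 9 and 10.** The C2=C3 double bond (flavonoid numbering) is cut, through 11. Both halves are purchasable, and the benzyl ether on the future O3 is present from the start. The forward condensation must favour the crossed product over self-condensation of 9, and the ester must be hydrolysed without harming the enol ether. The alkene geometry does not matter for 17, because both centres derived from it are erased in step 6.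

## Other disconnections considered

**Alternative 1:** The cut is O1–C2, with the C3 oxygen put in later in place of iodine. The 3-iodoflavone A1 goes back to the pentamethoxyphenyl ynone A2. In the forward step ICl would activate the alkyne of A2, an ortho methoxy oxygen would attack the alkyne carbon that bears ring B (6-endo-dig, forming O1–C2 and C3–I), and chloride would remove the methyl group from the resulting oxonium ion.
- In favour: the two ortho methoxyls of A2 are equivalent, so this plan uses the symmetry of ring A as well as the chosen one does (equal). Iodocyclisation of ortho-methoxyaryl ynones is a well-established reaction type, so its key step is mechanistically more secure than the chosen one (better). It reaches the chromone oxidation level directly and needs no O3 protecting group (better).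
- Against: A1 has iodine where the target needs oxygen. Turning a 3-iodochromone into a 3-hydroxychromone would need metal-catalysed hydroxylation or borylation–oxidation at a carbon flanked by the carbonyl and ring B, on a pyranone that hydroxide can open. The anisyl ring could also compete for ICl.
- Step economy: A2 would need a pentamethoxybenzoyl unit made in several steps from the same kind of tetramethoxyphenol, so the total would be about equal to the chosen seven steps. The chosen plan carries O3 from the first step; this one leaves its hardest transformation to the end.

**Alternative 2:** The cut is C3–C4. The flavan-3,4-diol A3 goes back to the dialdehyde A4. In the forward step SmI2 (divalent samarium) in THF would reduce the aromatic aldehyde of A4 to a ketyl, which would add to the tethered aliphatic aldehyde and close ring C as the 3,4-cis diol.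
- In favour: double oxidation of A3 would give the 3,4-dione, whose enol is 17. The endgame would thus be one step with no protecting group on O3 (better than the two steps after the chosen key step). Ketyl–aldehyde closure to six-membered cis diols is a dependable reaction type (equal or better in mechanistic security).
- Against: A4 contains an aldehyde alpha to both an aryloxy group and an aryl group, which should enolise, racemise and oxidise readily. Making A4 needs a crowded phenol to be alkylated and two aldehydes to be told apart, which costs protecting-group steps. The symmetry of ring A is not used. Three stereocentres are built only to be destroyed. The final oxidation must avoid glycol cleavage of the C3–C4 bond.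
- Step economy: about nine steps are expected, against seven.

**Alternative 3:** The cut is C8–C8a, preceded by C5–C4a. The 5,8-hydroquinone A5 goes back to the 4-hydroxycyclobutenone A6, which would come from dimethyl squarate A7 and the lithio derivative of the bromopyranone A8. In the forward step heating A6 would open the four-membered ring to a dienylketene (Moore rearrangement). Its ketene carbon would bond to the pyranone CH by 6π electrocyclisation, and tautomerisation would give A5.
- In favour: all four oxygens of ring A are placed by construction, with no functionalisation of a crowded arene. The key step is thermal, reagent-free and regiochemically fixed by connectivity (equal or better than a fluoride-triggered sealed-tube reaction). The benzyl ether on O3 is already present, so the last step is the same as in the chosen plan (equal).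
- Against: A5 is a para-hydroquinone that should oxidise readily to the 5,8-quinone. It needs two further O-methylations, one at the chelated 5-hydroxyl. Metalation of A8 competes with addition to its own pyranone carbonyl, and A8 has no short synthesis.
- Step economy: ten or more steps are expected. The chosen plan avoids this by buying ring A ready-made and using its symmetry.

Key step: step 5

Assumption: 1, 9 and 10 are taken as purchasable. 15 is carried as a racemate because both of its stereocentres are erased in step 6. The Z geometry of 12 (aryl trans to carboxyl) and the trans arrangement in 15 agree with their drawn structures, so neither needs correction.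

## Route

**Step 1**
Reactants: 1 1,2,3,4-tetramethoxybenzene
Product: 4 2,3,4,5-tetramethoxyphenol, via aryllithium 2 (not isolated), via lithium aryltrimethoxyborate 3 (not isolated)
Conditions: n-BuLi, TMEDA, THF, 0 °C; B(OMe)3, −78 °C → rt; AcOH, 30% aq. H2O2, 0 °C → rt
Reagents that add atoms: hydrogen peroxide, OO
Why: Directed ortho-metalation: the two ring hydrogens of 1 are equivalent and each is ortho to a methoxyl, so a single aryllithium forms. Boron trapping and peroxide-induced 1,2-shift of the aryl group from boron to oxygen (arylboronate oxidation) then give the phenol.

**Step 2**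
Reactants: 4 2,3,4,5-tetramethoxyphenol
Product: 5 2-bromo-3,4,5,6-tetramethoxyphenol
Conditions: NBS, CH2Cl2, −78 → 0 °C, dark
Reagents that add atoms: N-bromosuccinimide, O=C1CCC(=O)N1Br
Why: Electrophilic aromatic bromination: C6 is the only unsubstituted ring carbon of 4 and is activated by the ortho hydroxyl and the para methoxyl. Low temperature and exclusion of water are meant to suppress oxidation of the phenol.

**Step 3**
Reactants: 5 2-bromo-3,4,5,6-tetramethoxyphenol
Product: 8 2,3,4,5-tetramethoxy-6-(trimethylsilyl)phenyl trifluoromethanesulfonate, via silyl ether 6 (not isolated), via lithium silylphenoxide 7 (not isolated)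
Conditions: HMDS, THF, reflux, then evaporate; n-BuLi, THF, −78 °C; Tf2O, −78 → 0 °C
Reagents that add atoms: hexamethyldisilazane, C[Si](C)(C)N[Si](C)(C)C; trifluoromethanesulfonic anhydride, O=S(=O)(OS(=O)(=O)C(F)(F)F)C(F)(F)F
Why: O-silylation, bromine–lithium exchange and retro-Brook rearrangement (1,3 shift of silicon from oxygen to the carbanion, driven by formation of the phenoxide) place the silyl group exactly where bromine was. Phenoxide 7 is then trapped as its triflate.

**Step 4**
Reactants: 9 ethyl 2-(benzyloxy)acetate; 10 4-methoxybenzaldehyde
Product: 12 (Z)-2-(benzyloxy)-3-(4-methoxyphenyl)acrylic acid, via ethyl ester 11 (not isolated)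
Conditions: NaOEt, THF–EtOH, 0 °C → rt; then 2 M aq. NaOH, 50 °C; then aq. HCl, recrystallise
Reagents that add atoms: NaOH (sodium hydroxide), [Na+].[OH-]
Why: Claisen-type aldol condensation of the ester enolate of 9 with the non-enolisable aldehyde 10, followed by E1cB loss of hydroxide, should give the enoate as its thermodynamic Z isomer (aryl trans to the carbonyl group). Hydroxide then saponifies 11 in the same pot and the acid is purified by crystallisation.

**Step 5**
Reactants: 8 2,3,4,5-tetramethoxy-6-(trimethylsilyl)phenyl trifluoromethanesulfonate; 12 (Z)-2-(benzyloxy)-3-(4-methoxyphenyl)acrylic acid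
Product: 15 racemic trans-3-(benzyloxy)-5,6,7,8-tetramethoxy-2-(4-methoxyphenyl)chroman-4-one, via tetramethoxybenzyne 13 (not isolated), via 2'-hydroxychalcone 14 (not isolated)
Conditions: CsF (4 equiv), THF, 125 °C, sealed tube; 8 in 1.5-fold excess
Reagents that add atoms: none
Why: Fluoride attacks the silicon of 8 and the ortho triflate leaves, which releases the symmetric aryne 13. The carboxylate of 12 adds through oxygen to either aryne carbon; the aryl anion then adds to the adjacent ester carbonyl and the four-membered alkoxide opens with C–O cleavage, so the acyl group moves from oxygen to carbon (O1–C8a and C4–C4a) and the phenoxide of 14 results. The closest known reaction type is the fluoride-mediated insertion of arynes into the C–O bond of carboxylic acids to give ortho-hydroxyaryl ketones, which with cinnamic acids continues to flavanones; the acid used here differs only by its α-benzyloxy group. Ring C closes by 6-endo-trig oxa-Michael addition of the phenoxide oxygen to C2 (O1–C2), and the 6'-methoxyl, which twists the open enone out of conjugation, should favour the closed form. C2 and C3 are under thermodynamic control, since C3 epimerises through the enolate and C2 through reversible ring opening, so the diequatorial trans isomer is expected to prevail; the outcome is immaterial because step 6 erases both centres. The step needs acyl transfer to win over protonation of the aryl anion, which would stop at the aryl ester; this is served by the 1,3 placement of the ester carbonyl next to the anion, by aprotic THF at high temperature and by excess CsF, which holds the single acid proton as bifluoride until the C3 enolate takes it. Regiochemistry does not arise, because both ends of the aryne bond are equivalent.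

**Step 6**
Reactants: 15 racemic trans-3-(benzyloxy)-5,6,7,8-tetramethoxy-2-(4-methoxyphenyl)chroman-4-one
Product: 16 3-(benzyloxy)-5,6,7,8-tetramethoxy-2-(4-methoxyphenyl)-4H-chromen-4-one
Conditions: I2 (cat.), DMSO, 120 °C
Reagents that add atoms: none
Why: Iodine-mediated dehydrogenation of a flavanone with DMSO as terminal oxidant: enolisation toward C3, α-iodination and loss of HI across C2–C3, with the HI reoxidised by DMSO. Cis and trans 15 and any unclosed 14 (oxidative cyclisation of a 2'-hydroxychalcone) should converge on 16.

**Step 7**
Reactants: 16 3-(benzyloxy)-5,6,7,8-tetramethoxy-2-(4-methoxyphenyl)-4H-chromen-4-one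
Product: 17 3-hydroxy-5,6,7,8-tetramethoxy-2-(4-methoxyphenyl)-4H-chromen-4-one
Conditions: H2 (1 atm), 10% Pd/C (palladium on carbon), EtOAc–MeOH, rt
Reagents that add atoms: none
Why: Hydrogenolysis of a benzyl ether on Pd/C. Aryl methyl ethers are inert, and the tetrasubstituted C2=C3 bond of the chromone (a vinylogous ester) is not expected to be reduced at atmospheric pressure and room temperature.

## Compound list

1 | 1,2,3,4-tetramethoxybenzene | COc1ccc(OC)c(OC)c1OC | starting material
2 | (2,3,4,5-tetramethoxyphenyl)lithium | [Li]c1cc(OC)c(OC)c(OC)c1OC | intermediate (not isolated)
3 | lithium trimethoxy(2,3,4,5-tetramethoxyphenyl)borate | [Li+].CO[B-](OC)(OC)c1cc(OC)c(OC)c(OC)c1OC | intermediate (not isolated)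
4 | 2,3,4,5-tetramethoxyphenol | Oc1cc(OC)c(OC)c(OC)c1OC | intermediate
5 | 2-bromo-3,4,5,6-tetramethoxyphenol | Oc1c(Br)c(OC)c(OC)c(OC)c1OC | intermediate
6 | (2-bromo-3,4,5,6-tetramethoxyphenoxy)trimethylsilane | C[Si](C)(C)Oc1c(Br)c(OC)c(OC)c(OC)c1OC | intermediate (not isolated)
7 | lithium 2,3,4,5-tetramethoxy-6-(trimethylsilyl)phenolate | [Li+].[O-]c1c([Si](C)(C)C)c(OC)c(OC)c(OC)c1OC | intermediate (not isolated)
8 | 2,3,4,5-tetramethoxy-6-(trimethylsilyl)phenyl trifluoromethanesulfonate | COc1c(OC)c(OC)c([Si](C)(C)C)c(OS(=O)(=O)C(F)(F)F)c1OC | intermediate
9 | ethyl 2-(benzyloxy)acetate | CCOC(=O)COCc1ccccc1 | starting material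
10 | 4-methoxybenzaldehyde | COc1ccc(C=O)cc1 | starting material
11 | ethyl (Z)-2-(benzyloxy)-3-(4-methoxyphenyl)acrylate | COc1ccc(/C=C(\OCc2ccccc2)C(=O)OCC)cc1 | intermediate (not isolated)
12 | (Z)-2-(benzyloxy)-3-(4-methoxyphenyl)acrylic acid | COc1ccc(/C=C(\OCc2ccccc2)C(=O)O)cc1 | intermediate
13 | 3,4,5,6-tetramethoxybenzyne | COC1=C(OC)C(OC)=C(OC)C#C1 | intermediate (not isolated)
14 | (Z)-2-(benzyloxy)-1-(2-hydroxy-3,4,5,6-tetramethoxyphenyl)-3-(4-methoxyphenyl)prop-2-en-1-one (present as its phenoxide in the flask) | COc1ccc(/C=C(\OCc2ccccc2)C(=O)c2c(O)c(OC)c(OC)c(OC)c2OC)cc1 | intermediate (not isolated)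
15 | racemic trans-3-(benzyloxy)-5,6,7,8-tetramethoxy-2-(4-methoxyphenyl)chroman-4-one, (2S,3S) enantiomer drawn | COc1ccc([C@@H]2Oc3c(OC)c(OC)c(OC)c(OC)c3C(=O)[C@H]2OCc2ccccc2)cc1 | intermediate
16 | 3-(benzyloxy)-5,6,7,8-tetramethoxy-2-(4-methoxyphenyl)-4H-chromen-4-one | COc1ccc(-c2oc3c(OC)c(OC)c(OC)c(OC)c3c(=O)c2OCc2ccccc2)cc1 | intermediate
17 | 3-hydroxy-5,6,7,8-tetramethoxy-2-(4-methoxyphenyl)-4H-chromen-4-one | COc1ccc(-c2oc3c(OC)c(OC)c(OC)c(OC)c3c(=O)c2O)cc1 | target

## Step count and least certain steps

Total step count: 7. Longest linear sequence: 6 steps (steps 1, 2, 3, 5, 6, 7); the acid arm joins after one step (step 4).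

**Step 5 (key step).** What may go wrong:
- protonation of the ortho aryl anion before it reaches the ester carbonyl, so that the reaction stops at O-arylation of the acid;
- slow conjugate addition of the phenoxide, because the α-benzyloxy and 4-methoxyphenyl groups both lower the electrophilicity of C2;
- O-arylation of the phenoxide of 14 by a second aryne.

Fallback: this sets out from 5 and 12. They are coupled (DCC, DMAP, CH2Cl2) to 2-bromo-3,4,5,6-tetramethoxyphenyl (Z)-2-(benzyloxy)-3-(4-methoxyphenyl)acrylate F1. F1 is treated with n-BuLi in THF at −100 °C. Bromine–lithium exchange then generates the same ortho-metalated aryl ester in a proton-free medium, and anionic Fries rearrangement should give 14 after an NH4Cl quench. Warming 14 with NaOAc in EtOH closes it to 15, where the route is rejoined; 14 may also be taken straight into step 6.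

**Step 2.** What may go wrong: oxidation of the very electron-rich phenol (oxidative demethylation toward a methoxybenzoquinone) in competition with ring bromination. Fallback: this sets out from 4 and avoids electrophilic halogen altogether. Addition of 4 to isopropyl isocyanate (cat. Et3N) gives 2,3,4,5-tetramethoxyphenyl isopropylcarbamate F2. Carbamate-directed ortho-metalation (TMSOTf, TMEDA; n-BuLi, −78 °C; TMSCl) gives 2,3,4,5-tetramethoxy-6-(trimethylsilyl)phenyl isopropylcarbamate F3. Carbamate cleavage and triflation in one pot (DBU, Et2NH, MeCN, 40 °C; then PhNTf2) returns to the route at 8, bypassing steps 2 and 3.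

**Step 4.** What may go wrong: self-condensation of 9, early saponification of 9 by the water released, and incomplete dehydration of the aldol. Fallback: this sets out from 9 and 10. A directed aldol addition (LDA, THF, −78 °C) gives ethyl 2-(benzyloxy)-3-hydroxy-3-(4-methoxyphenyl)propanoate F4 as a diastereomer mixture. Mesylation (MsCl, Et3N) gives ethyl 2-(benzyloxy)-3-(4-methoxyphenyl)-3-(methylsulfonyloxy)propanoate F5, and elimination with DBU gives 11. Hydrolysis with LiOH in THF–water returns to the route at 12.

**Step 6.** What may go wrong: acid-promoted loss of the 5-O-methyl group or of the benzyl group by HI at 120 °C, iodination of the electron-rich ring B, or slow enolisation toward the substituted C3. Fallback: this sets out from 15 and reverses the order of the last two operations. Hydrogenolysis (H2, Pd/C (palladium on carbon), EtOAc) gives racemic trans-3-hydroxy-5,6,7,8-tetramethoxy-2-(4-methoxyphenyl)chroman-4-one F6. This dihydroflavonol is then oxidised under buffered conditions (I2, KOAc, AcOH, reflux), which returns to the route at 17.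

## Further compounds

F1 | step 5 | 2-bromo-3,4,5,6-tetramethoxyphenyl (Z)-2-(benzyloxy)-3-(4-methoxyphenyl)acrylate | COc1ccc(/C=C(\OCc2ccccc2)C(=O)Oc2c(Br)c(OC)c(OC)c(OC)c2OC)cc1
F2 | step 2 | 2,3,4,5-tetramethoxyphenyl isopropylcarbamate | COc1cc(OC(=O)NC(C)C)c(OC)c(OC)c1OC
F3 | step 2 | 2,3,4,5-tetramethoxy-6-(trimethylsilyl)phenyl isopropylcarbamate | COc1c(OC)c(OC)c([Si](C)(C)C)c(OC(=O)NC(C)C)c1OC
F4 | step 4 | ethyl 2-(benzyloxy)-3-hydroxy-3-(4-methoxyphenyl)propanoate (diastereomer mixture, racemic) | CCOC(=O)C(OCc1ccccc1)C(O)c1ccc(OC)cc1
F5 | step 4 | ethyl 2-(benzyloxy)-3-(4-methoxyphenyl)-3-(methylsulfonyloxy)propanoate (diastereomer mixture, racemic) | CCOC(=O)C(OCc1ccccc1)C(OS(C)(=O)=O)c1ccc(OC)cc1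
F6 | step 6 | racemic trans-3-hydroxy-5,6,7,8-tetramethoxy-2-(4-methoxyphenyl)chroman-4-one, (2S,3S) enantiomer drawn | COc1ccc([C@@H]2Oc3c(OC)c(OC)c(OC)c(OC)c3C(=O)[C@H]2O)cc1
A1 | alternative 1 | 3-iodo-5,6,7,8-tetramethoxy-2-(4-methoxyphenyl)-4H-chromen-4-one | COc1ccc(-c2oc3c(OC)c(OC)c(OC)c(OC)c3c(=O)c2I)cc1
A2 | alternative 1 | 3-(4-methoxyphenyl)-1-(2,3,4,5,6-pentamethoxyphenyl)prop-2-yn-1-one | COc1ccc(C#CC(=O)c2c(OC)c(OC)c(OC)c(OC)c2OC)cc1
A3 | alternative 2 | racemic 2,3-trans-3,4-cis-5,6,7,8-tetramethoxy-2-(4-methoxyphenyl)chromane-3,4-diol, (2S,3R,4R) enantiomer drawn | COc1ccc([C@@H]2Oc3c(OC)c(OC)c(OC)c(OC)c3[C@@H](O)[C@H]2O)cc1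
A4 | alternative 2 | racemic 2,3,4,5-tetramethoxy-6-[1-(4-methoxyphenyl)-2-oxoethoxy]benzaldehyde | COc1ccc(C(C=O)Oc2c(C=O)c(OC)c(OC)c(OC)c2OC)cc1
A5 | alternative 3 | 3-(benzyloxy)-5,8-dihydroxy-6,7-dimethoxy-2-(4-methoxyphenyl)-4H-chromen-4-one | COc1ccc(-c2oc3c(O)c(OC)c(OC)c(O)c3c(=O)c2OCc2ccccc2)cc1
A6 | alternative 3 | racemic 4-[5-(benzyloxy)-6-(4-methoxyphenyl)-4-oxo-4H-pyran-3-yl]-4-hydroxy-2,3-dimethoxycyclobut-2-en-1-one | COC1=C(OC)C(O)(c2coc(-c3ccc(OC)cc3)c(OCc3ccccc3)c2=O)C1=O
A7 | alternative 3 | dimethyl squarate (3,4-dimethoxycyclobut-3-ene-1,2-dione) | COC1=C(OC)C(=O)C1=O
A8 | alternative 3 | 3-(benzyloxy)-5-bromo-2-(4-methoxyphenyl)-4H-pyran-4-one | COc1ccc(-c2occ(Br)c(=O)c2OCc2ccccc2)cc1
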